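**Retrosynthetic overview**
- Labels: C1 (alkyne CH) to C15 (ethyl CH3); ring A = oxolane O/C3–C6, ring B = oxolane O/C4–C7, ring C = oxane O/C9–C13.
- Last ring: ring B and the C8–Br bond together, by 5-exo bromoetherification of a Z C7=C8 alkene with the C4 hydroxyl of ring A.
- C6–C7: an alkynylsilane adds to the ring-A oxocarbenium ion, joining the west and east fragments; semihydrogenation then gives the Z alkene.
- Ring C (east): Achmatowicz rearrangement and Kishi reduction of a furyl propargyl alcohol; C12–Br by conjugate HBr addition, C10–Br by inversion of an axial alcohol.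
- Ring A (west), key C–C bond C3–C4: an α-alkoxyallyl anion equivalent (the oxygen-bearing C4 acts as donor) adds to an ynal and sets both carbinol centres at once; ring order C, A, B.

Assumption: 1, 2, 10, 11, (+)-Ipc2BOMe and (R,R)-ProPhenol are bought; the reagent enantiomers named are those expected to give the drawn configurations, and the antipode is used if the sense of induction proves opposite.

**West fragment**

Step 1
Reactants: 1 3-(triisopropylsilyl)prop-2-ynal; 2 allyl methoxymethyl ether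
Product: 4 (3S,4S)-4-(methoxymethoxy)-1-(triisopropylsilyl)hex-5-en-1-yn-3-ol, via Z-alkoxyallylborane 3 (not isolated)
Conditions: 2, s-BuLi, THF, −78 °C; (+)-Ipc2BOMe; BF3·OEt2; then 1, −78 °C; NaOH, H2O2, 0 °C → rt
Reagents that add atoms: none
Why: Brown asymmetric γ-alkoxyallylboration, in which the metalated allyl ether is an α-alkoxy carbanion equivalent so that C4 (by natural polarity an acceptor, like the aldehyde carbon C3) attacks as the donor; the closed chair transition state with the Z enol ether gives the syn C3/C4 relationship and the Ipc groups direct attack to the Re face of 1, giving 3S,4S.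

Step 2
Reactants: 4 (3S,4S)-4-(methoxymethoxy)-1-(triisopropylsilyl)hex-5-en-1-yn-3-ol
Product: 6 (3S,4S)-3-(methoxymethoxy)-6-(triisopropylsilyl)hex-5-yne-1,4-diol, via bis-borane 5 (not isolated)
Conditions: 9-BBN (2.5 equiv), THF, 0 °C → rt; then NaOH, H2O2, 0 °C
Reagents that add atoms: hydrogen peroxide, OO
Why: Anti-Markovnikov hydroboration–oxidation of the terminal alkene places the hydroxyl on C6, the bulky borane leaving the hindered silylalkyne untouched; no stereocentre is formed.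

Step 3
Reactants: 6 (3S,4S)-3-(methoxymethoxy)-6-(triisopropylsilyl)hex-5-yne-1,4-diol
Product: 7 (4S,5S)-4-(methoxymethoxy)-5-[(triisopropylsilyl)ethynyl]oxolan-2-one
Conditions: TEMPO (0.2 equiv), PhI(OAc)2 (2.5 equiv), CH2Cl2, rt
Reagents that add atoms: none
Why: TEMPO/PhI(OAc)2 oxidative lactonisation oxidises only the primary alcohol; the aldehyde closes onto the C3 hydroxyl and the lactol is oxidised on to the lactone, which forms ring A with both stereocentres untouched.

Step 4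
Reactants: 7 (4S,5S)-4-(methoxymethoxy)-5-[(triisopropylsilyl)ethynyl]oxolan-2-one
Product: 9 (4S,5S)-4-(methoxymethoxy)-5-[(triisopropylsilyl)ethynyl]oxolan-2-yl acetate (both C2 epimers), via aluminium lactolate 8 (not isolated)
Conditions: i-Bu2AlH, CH2Cl2, −78 °C; then pyridine, DMAP, Ac2O, −78 → −20 °C
Reagents that add atoms: acetic anhydride, CC(=O)OC(C)=O
Why: Reductive acetylation (Rychnovsky protocol) traps the aluminium hemiacetal as the anomeric acetate; the C6 configuration is irrelevant because it is ionised in step 11.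

**East fragment**

Step 5
Reactants: 10 5-ethylfuran-2-carbaldehyde; 11 ethynyltrimethylsilane
Product: 12 (1R)-1-(5-ethylfuran-2-yl)-3-(trimethylsilyl)prop-2-yn-1-ol
Conditions: (R,R)-ProPhenol (10 mol %), Me2Zn, PhMe, 0 °C; aq. NH4Cl
Reagents that add atoms: none
Why: Trost dinuclear zinc–ProPhenol alkynylation of a heteroaryl aldehyde; the chiral zinc complex controls the aldehyde face and sets the carbinol centre (C9, R).

Step 6
Reactants: 12 (1R)-1-(5-ethylfuran-2-yl)-3-(trimethylsilyl)prop-2-yn-1-ol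
Product: 13 (2R)-6-ethyl-6-hydroxy-2-[(trimethylsilyl)ethynyl]-2H-pyran-3(6H)-one (both C6 epimers)
Conditions: NBS, NaHCO3, NaOAc, THF/H2O (4:1), 0 °C
Reagents that add atoms: water, O
Why: Achmatowicz rearrangement: oxidative opening of the furan to the Z-enedione and recyclisation by the carbinol oxygen give the pyranone with O–C9, the C10 ketone and the C11=C12 enone in place; C9 is retained under the buffered conditions.

Step 7
Reactants: 13 (2R)-6-ethyl-6-hydroxy-2-[(trimethylsilyl)ethynyl]-2H-pyran-3(6H)-one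
Product: 14 (2R,6S)-6-ethyl-2-[(trimethylsilyl)ethynyl]-2H-pyran-3(6H)-one
Conditions: Et3SiH, CF3CO2H, CH2Cl2, −40 → 0 °C
Reagents that add atoms: none
Why: Kishi reduction: the hemiketal ionises to the cyclic oxocarbenium ion and hydride adds axially, anti to the C9 substituent, giving the 2,6-cis ring (C13, S).

Step 8
Reactants: 14 (2R,6S)-6-ethyl-2-[(trimethylsilyl)ethynyl]-2H-pyran-3(6H)-one
Product: 16 (2R,5R,6S)-5-bromo-6-ethyl-2-[(trimethylsilyl)ethynyl]oxan-3-one, via silyl enol ether 15 (not isolated)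
Conditions: Me3SiBr, CH2Cl2, −40 °C; then pH 7 phosphate buffer, 0 °C
Reagents that add atoms: bromotrimethylsilane, C[Si](C)(C)Br
Why: Conjugate addition of bromide to the silyl-activated enone (1,4-hydrobromination) occurs at C12 anti to the adjacent ethyl group, as for 4-substituted cyclohexenones; this also gives the more stable trans-diequatorial product (C12, R).

Step 9
Reactants: 16 (2R,5R,6S)-5-bromo-6-ethyl-2-[(trimethylsilyl)ethynyl]oxan-3-one
Product: 17 (2R,3R,5R,6S)-5-bromo-6-ethyl-2-[(trimethylsilyl)ethynyl]oxan-3-ol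
Conditions: LiBH(s-Bu)3, THF, −78 °C; aq. NH4Cl
Reagents that add atoms: none
Why: The bulky hydride attacks the chair ketone from the equatorial side, giving the axial C10 alcohol cis to the C9 alkynyl group; the low temperature suppresses loss of HBr from the β-bromo ketone.

Step 10
Reactants: 17 (2R,3R,5R,6S)-5-bromo-6-ethyl-2-[(trimethylsilyl)ethynyl]oxan-3-ol
Product: 18 {[(2R,3S,5R,6S)-3,5-dibromo-6-ethyloxan-2-yl]ethynyl}trimethylsilane
Conditions: CBr4, P(n-C8H17)3, PhMe, 70 °C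
Reagents that add atoms: tetrabromomethane, BrC(Br)(Br)Br
Why: Appel bromination displaces the axial alkoxyphosphonium group by SN2 with inversion, giving the equatorial C10 bromide (S) and an all-equatorial ring C; the neighbouring alkynyl group is small and linear.

**Union and end game**

Step 11
Reactants: 9 (4S,5S)-4-(methoxymethoxy)-5-[(triisopropylsilyl)ethynyl]oxolan-2-yl acetate; 18 {[(2R,3S,5R,6S)-3,5-dibromo-6-ethyloxan-2-yl]ethynyl}trimethylsilane
Product: 19 triisopropyl{[(2S,3S,5S)-5-{[(2R,3S,5R,6S)-3,5-dibromo-6-ethyloxan-2-yl]ethynyl}-3-(methoxymethoxy)oxolan-2-yl]ethynyl}silane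
Conditions: Me3SiOTf (0.3 equiv), CH2Cl2, −78 → −30 °C
Reagents that add atoms: none
Why: Ionisation of 9 gives the ring-A oxocarbenium ion, which the alkynylsilane attacks at its silicon-bearing carbon (ipso-desilylative C-glycosylation of Isobe type; the triisopropylsilyl alkyne is too hindered to compete); attack on the inside face of the envelope with the C4 alkoxy group pseudoaxial (Woerpel model) puts C7 cis to the C4 oxygen, giving the all-cis ring A (C6, S).

Step 12
Reactants: 19 triisopropyl{[(2S,3S,5S)-5-{[(2R,3S,5R,6S)-3,5-dibromo-6-ethyloxan-2-yl]ethynyl}-3-(methoxymethoxy)oxolan-2-yl]ethynyl}silane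
Product: 20 triisopropyl{[(2S,3S,5S)-5-{(Z)-2-[(2R,3S,5R,6S)-3,5-dibromo-6-ethyloxan-2-yl]ethenyl}-3-(methoxymethoxy)oxolan-2-yl]ethynyl}silane
Conditions: H2 (1 atm), Pd/CaCO3 poisoned with Pb(OAc)2, quinoline, EtOAc, rt
Reagents that add atoms: none
Why: Lindlar semihydrogenation adds H2 syn to the internal C7≡C8 alkyne to give the Z alkene; the bulky silylalkyne and the secondary bromides are inert on the poisoned catalyst.

Step 13
Reactants: 20 triisopropyl{[(2S,3S,5S)-5-{(Z)-2-[(2R,3S,5R,6S)-3,5-dibromo-6-ethyloxan-2-yl]ethenyl}-3-(methoxymethoxy)oxolan-2-yl]ethynyl}silane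
Product: 21 (2S,3S,5S)-5-{(Z)-2-[(2R,3S,5R,6S)-3,5-dibromo-6-ethyloxan-2-yl]ethenyl}-2-[(triisopropylsilyl)ethynyl]oxolan-3-ol
Conditions: HCl (1 M in MeOH), 40 °C
Reagents that add atoms: none
Why: Acid-catalysed acetal exchange with methanol removes the methoxymethyl group and frees the C4 hydroxyl; ethers, bromides and the silylalkyne tolerate it.

Step 14
Reactants: 21 (2S,3S,5S)-5-{(Z)-2-[(2R,3S,5R,6S)-3,5-dibromo-6-ethyloxan-2-yl]ethenyl}-2-[(triisopropylsilyl)ethynyl]oxolan-3-ol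
Product: 22 triisopropyl{[(1S,3S,4S,6S)-3-{(R)-bromo[(2S,3S,5R,6S)-3,5-dibromo-6-ethyloxan-2-yl]methyl}-2,5-dioxabicyclo[2.2.1]heptan-6-yl]ethynyl}silane
Conditions: NBS, MeCN, 0 °C → rt, dark
Reagents that add atoms: N-bromosuccinimide, O=C1CCC(=O)N1Br
Why: 5-exo bromoetherification: A(1,3) strain of the Z alkene holds C6–H in the alkene plane, so the cis C4 hydroxyl reaches C7 from the C5 side with C8 exo (C7, S), and anti opening of the bromonium ion places bromine on C8 (R), closing ring B.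

Step 15
Reactants: 22 triisopropyl{[(1S,3S,4S,6S)-3-{(R)-bromo[(2S,3S,5R,6S)-3,5-dibromo-6-ethyloxan-2-yl]methyl}-2,5-dioxabicyclo[2.2.1]heptan-6-yl]ethynyl}silane
Product: 23 (1S,3S,4S,6S)-3-{(R)-bromo[(2S,3S,5R,6S)-3,5-dibromo-6-ethyloxan-2-yl]methyl}-6-ethynyl-2,5-dioxabicyclo[2.2.1]heptane
Conditions: n-Bu4NF, AcOH, THF, 0 °C
Reagents that add atoms: none
Why: Fluoride-induced protodesilylation of the alkynylsilane; the acetic acid buffer keeps the medium too weakly basic to eliminate HBr, and no stereocentre is touched.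

**Compound list**
1 | 3-(triisopropylsilyl)prop-2-ynal | CC(C)[Si](C(C)C)(C(C)C)C#CC=O | starting material
2 | allyl methoxymethyl ether | C=CCOCOC | starting material
3 | [(Z)-3-(methoxymethoxy)prop-2-en-1-yl]diisopinocampheylborane (Ipc groups as in (+)-isopinocampheol) | COCO/C=C\CB([C@H]1C[C@H]2C[C@@H]([C@@H]1C)C2(C)C)[C@H]1C[C@H]2C[C@@H]([C@@H]1C)C2(C)C | intermediate
4 | (3S,4S)-4-(methoxymethoxy)-1-(triisopropylsilyl)hex-5-en-1-yn-3-ol | CC(C)[Si](C(C)C)(C(C)C)C#C[C@H](O)[C@@H](OCOC)C=C | intermediate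
5 | adduct of 4 carrying 9-borabicyclo[3.3.1]nonan-9-yl groups on C6 and on the C3 oxygen | CC(C)[Si](C(C)C)(C(C)C)C#C[C@H](OB1C2CCCC1CCC2)[C@@H](OCOC)CCB1C2CCCC1CCC2 | intermediate
6 | (3S,4S)-3-(methoxymethoxy)-6-(triisopropylsilyl)hex-5-yne-1,4-diol | CC(C)[Si](C(C)C)(C(C)C)C#C[C@H](O)[C@@H](OCOC)CCO | intermediate
7 | (4S,5S)-4-(methoxymethoxy)-5-[(triisopropylsilyl)ethynyl]oxolan-2-one | CC(C)[Si](C(C)C)(C(C)C)C#C[C@@H]1OC(=O)C[C@@H]1OCOC | intermediate
8 | diisobutylaluminium lactolate of 7 | CC(C)[Si](C(C)C)(C(C)C)C#C[C@@H]1OC(O[Al](CC(C)C)CC(C)C)C[C@@H]1OCOC | intermediate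
9 | (4S,5S)-4-(methoxymethoxy)-5-[(triisopropylsilyl)ethynyl]oxolan-2-yl acetate (both C2 epimers) | CC(C)[Si](C(C)C)(C(C)C)C#C[C@@H]1OC(OC(C)=O)C[C@@H]1OCOC | intermediate
10 | 5-ethylfuran-2-carbaldehyde | CCc1ccc(C=O)o1 | starting material
11 | ethynyltrimethylsilane | C[Si](C)(C)C#C | starting material
12 | (1R)-1-(5-ethylfuran-2-yl)-3-(trimethylsilyl)prop-2-yn-1-ol | C[Si](C)(C)C#C[C@@H](O)c1ccc(CC)o1 | intermediate
13 | (2R)-6-ethyl-6-hydroxy-2-[(trimethylsilyl)ethynyl]-2H-pyran-3(6H)-one (both C6 epimers) | C[Si](C)(C)C#C[C@H]1OC(O)(CC)C=CC1=O | intermediate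
14 | (2R,6S)-6-ethyl-2-[(trimethylsilyl)ethynyl]-2H-pyran-3(6H)-one | C[Si](C)(C)C#C[C@H]1O[C@@H](CC)C=CC1=O | intermediate
15 | (2R,5R,6S)-5-bromo-6-ethyl-3-(trimethylsilyloxy)-2-[(trimethylsilyl)ethynyl]-5,6-dihydro-2H-pyran | C[Si](C)(C)C#C[C@H]1O[C@@H](CC)[C@H](Br)C=C1O[Si](C)(C)C | intermediate
16 | (2R,5R,6S)-5-bromo-6-ethyl-2-[(trimethylsilyl)ethynyl]oxan-3-one | C[Si](C)(C)C#C[C@H]1O[C@@H](CC)[C@H](Br)CC1=O | intermediate
17 | (2R,3R,5R,6S)-5-bromo-6-ethyl-2-[(trimethylsilyl)ethynyl]oxan-3-ol | C[Si](C)(C)C#C[C@H]1O[C@@H](CC)[C@H](Br)C[C@H]1O | intermediate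
18 | {[(2R,3S,5R,6S)-3,5-dibromo-6-ethyloxan-2-yl]ethynyl}trimethylsilane | C[Si](C)(C)C#C[C@H]1O[C@@H](CC)[C@H](Br)C[C@@H]1Br | intermediate
19 | triisopropyl{[(2S,3S,5S)-5-{[(2R,3S,5R,6S)-3,5-dibromo-6-ethyloxan-2-yl]ethynyl}-3-(methoxymethoxy)oxolan-2-yl]ethynyl}silane | CC(C)[Si](C(C)C)(C(C)C)C#C[C@@H]1O[C@@H](C[C@@H]1OCOC)C#C[C@H]1O[C@@H](CC)[C@H](Br)C[C@@H]1Br | intermediate
20 | triisopropyl{[(2S,3S,5S)-5-{(Z)-2-[(2R,3S,5R,6S)-3,5-dibromo-6-ethyloxan-2-yl]ethenyl}-3-(methoxymethoxy)oxolan-2-yl]ethynyl}silane | CC(C)[Si](C(C)C)(C(C)C)C#C[C@@H]1O[C@@H](C[C@@H]1OCOC)/C=C\[C@H]1O[C@@H](CC)[C@H](Br)C[C@@H]1Br | intermediate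
21 | (2S,3S,5S)-5-{(Z)-2-[(2R,3S,5R,6S)-3,5-dibromo-6-ethyloxan-2-yl]ethenyl}-2-[(triisopropylsilyl)ethynyl]oxolan-3-ol | CC(C)[Si](C(C)C)(C(C)C)C#C[C@@H]1O[C@@H](C[C@@H]1O)/C=C\[C@H]1O[C@@H](CC)[C@H](Br)C[C@@H]1Br | intermediate
22 | triisopropyl{[(1S,3S,4S,6S)-3-{(R)-bromo[(2S,3S,5R,6S)-3,5-dibromo-6-ethyloxan-2-yl]methyl}-2,5-dioxabicyclo[2.2.1]heptan-6-yl]ethynyl}silane | CC(C)[Si](C(C)C)(C(C)C)C#C[C@@H]1O[C@H]2C[C@@H]1O[C@@H]2[C@@H](Br)[C@H]1O[C@@H](CC)[C@H](Br)C[C@@H]1Br | intermediate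
23 | (1S,3S,4S,6S)-3-{(R)-bromo[(2S,3S,5R,6S)-3,5-dibromo-6-ethyloxan-2-yl]methyl}-6-ethynyl-2,5-dioxabicyclo[2.2.1]heptane | C#C[C@@H]1O[C@H]2C[C@@H]1O[C@@H]2[C@@H](Br)[C@H]1O[C@@H](CC)[C@H](Br)C[C@@H]1Br | target

**Step count**
Total: 15 steps. Longest linear sequence: 11 steps (steps 5–15, from 10 and 11 to 23); the west branch (steps 1–4) joins at step 11.

**Steps most likely to fail**

Step 14. The ring being closed is a strained 2,5-dioxabicyclo[2.2.1]heptane, and 6-endo closure onto C8 or plain addition across the alkene could compete. Fallback: from 21, Hg(O2CCF3)2 in MeCN at 0 °C followed by aqueous KBr gives, by anti oxymercuration with the same face selection, the organomercury bromide F1. Br2 in pyridine at 0 °C then replaces mercury by bromine with retention, and the route is rejoined at 22.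

Step 11. The α-oxygenated, β-brominated alkynylsilane 18 may be too weak a nucleophile, and the acetal oxygen on C4 could erode the cis selectivity. Fallback: from 18, K2CO3 in MeOH gives the terminal alkyne F2. n-BuLi, B(OMe)3 and then aqueous KHF2 convert it into the potassium alkynyltrifluoroborate F3, a much stronger alkynyl donor. F3 is coupled with 9 (BF3·OEt2, MeCN, −40 °C) by alkynyl transfer from boron, and the route is rejoined at 19.

Step 12. The internal alkyne is flanked by two ring carbons, so forcing conditions could over-reduce it or touch the silylalkyne. Fallback: from 19, (c-C6H11)2BH in THF at 0 °C adds syn across C7≡C8 to give the alkenylborane F4 (drawn with boron on C7; the C8 isomer behaves the same). Protonolysis with AcOH at room temperature proceeds with retention and rejoins the route at 20.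

**Further compounds**
F1 | step 14 | bromo{(R)-[(2S,3S,5R,6S)-3,5-dibromo-6-ethyloxan-2-yl][(1S,3S,4S,6S)-6-[(triisopropylsilyl)ethynyl]-2,5-dioxabicyclo[2.2.1]heptan-3-yl]methyl}mercury | CC(C)[Si](C(C)C)(C(C)C)C#C[C@@H]1O[C@H]2C[C@@H]1O[C@@H]2[C@@H]([Hg]Br)[C@H]1O[C@@H](CC)[C@H](Br)C[C@@H]1Br
F2 | step 11 | (2R,3S,5R,6S)-3,5-dibromo-6-ethyl-2-ethynyloxane | C#C[C@H]1O[C@@H](CC)[C@H](Br)C[C@@H]1Br
F3 | step 11 | potassium {[(2R,3S,5R,6S)-3,5-dibromo-6-ethyloxan-2-yl]ethynyl}trifluoroborate | [K+].F[B-](F)(F)C#C[C@H]1O[C@@H](CC)[C@H](Br)C[C@@H]1Br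
F4 | step 12 | dicyclohexyl (Z)-alkenylborane from syn addition of (c-C6H11)2BH to C7≡C8 of 19 (boron on C7) | CC(C)[Si](C(C)C)(C(C)C)C#C[C@@H]1O[C@@H](C[C@@H]1OCOC)/C(B(C1CCCCC1)C1CCCCC1)=C\[C@H]1O[C@@H](CC)[C@H](Br)C[C@@H]1Br
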